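Locants are iridal locants: C1 aldehyde carbon, C2=C7 exocyclic alkene, ring C6–C7–C8–C9–C10–C11 (C10 carbinol carbon, C9 the ring CH2 next to it), C3–C5 arm on C6, C12–C24 chain on C11.
Target 32 <= cyclohexanol ester 28 (ester to enal, desilylation, two acetylations); 28 <= acyclic iodo ketone 26 by closing the only ring, last, between C9 and C10 (samarium Barbier addition; C10 is set in the closure).
Feature that allows this: C10 is the carbonyl carbon of a methyl ketone on quaternary C11 and lies 1,6 to primary C9, and the exocyclic tetrasubstituted C7=C2 alkene (ester cis to C6) exerts allylic 1,3-strain that fixes the chair of the forming ring C6–C11.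
26 <= acid 18 via β-keto ester, (E)-enol tosylate and retentive vinylation (Z alkene), Wacker oxidation (C10 ketone), hydroboration and iodination; 18 <= ester 15 by an enantioselective Ireland–Claisen rearrangement (C6–C11 bond, both stereocentres).
15 <= acid 14 + C20 allylic alcohol 12, itself from pent-4-ynal, a formyl ylide and geranyl chloride (CBS reduction sets C16, carboalumination the allylic terminus); there is one ring only, formed in step 16.

Key step: step 16

Remark: TBS = tert-butyldimethylsilyl, TBSO = its oxy group. The CIP letters at C6 and C11 change along the route only because substituent priorities change; the spatial arrangement is that of the target throughout.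
Assumption: the (S,S)-bromodiazaborolidine controller of step 9, BrB1N(S(=O)(=O)c2cc(C(F)(F)F)cc(C(F)(F)F)c2)[C@@H](c2ccccc2)[C@H](c2ccccc2)N1S(=O)(=O)c1cc(C(F)(F)F)cc(C(F)(F)F)c1, is taken to give acid 18; the sense of induction is assigned by analogy with simple crotyl and geranyl esters, and the (R,R)-controller would be used if it proved opposite.

Step 1
Reactants: 1 pent-4-ynal; 2 2-(triphenylphosphoranylidene)propanal
Product: 3 (E)-2-methylhept-2-en-6-ynal
Conditions: toluene, 80 °C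
Reagents that add atoms: none
Why: Wittig olefination with the stabilised formyl ylide should give the (E)-trisubstituted enal under thermodynamic control, and the hindered conjugated product aldehyde does not react further.

Step 2
Reactants: 4 geranyl chloride; 3 (E)-2-methylhept-2-en-6-ynal
Product: 6 rac-(5E,9E)-6,10,14-trimethylpentadeca-5,9,13-trien-1-yn-7-ol, via geranylbarium chloride 5 (not isolated)
Conditions: Ba (from BaI2 and 2 LiC12H10, lithium biphenylide), THF, rt; 4, −78 °C; then 3 (0.45 equiv), −78 °C; aq. NH4Cl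
Reagents that add atoms: none
Why: Allylbarium addition: geranylbarium reagents add 1,2 to aldehydes through the unsubstituted alpha carbon with retention of the (E) alkene, the excess covering deprotonation of the alkyne; the carbinol centre is racemic here and is re-set in steps 3 and 4.

Step 3
Reactants: 6 rac-(5E,9E)-6,10,14-trimethylpentadeca-5,9,13-trien-1-yn-7-ol
Product: 7 (5E,9E)-6,10,14-trimethylpentadeca-5,9,13-trien-1-yn-7-one
Conditions: Dess–Martin periodinane, NaHCO3, CH2Cl2, 0 °C → rt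
Reagents that add atoms: none
Why: Dess–Martin oxidation under bicarbonate buffering should give the enone without moving the beta,gamma-alkene into conjugation.

Step 4
Reactants: 7 (5E,9E)-6,10,14-trimethylpentadeca-5,9,13-trien-1-yn-7-one
Product: 8 (5E,7R,9E)-6,10,14-trimethylpentadeca-5,9,13-trien-1-yn-7-ol
Conditions: (S)-2-methyl-CBS-oxazaborolidine (0.2 equiv), catecholborane (1.8 equiv), toluene, −78 °C; aq. NaOH
Reagents that add atoms: none
Why: Corey–Bakshi–Shibata reduction: the 1-methylalkenyl group acts as the large substituent, so the (S)-oxazaborolidine should deliver hydride to give the 7R alcohol (C16 of the target), and catecholborane at −78 °C spares the terminal alkyne.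

Step 5
Reactants: 8 (5E,7R,9E)-6,10,14-trimethylpentadeca-5,9,13-trien-1-yn-7-ol
Product: 9 (5E,7R,9E)-7-(TBSO)-6,10,14-trimethylpentadeca-5,9,13-trien-1-yne
Conditions: TBSCl, imidazole, DMF, rt
Reagents that add atoms: tert-butyldimethylsilyl chloride, C[Si](C)(Cl)C(C)(C)C
Why: Imidazole-promoted silylation protects the secondary allylic alcohol as a silyl ether that survives all steps up to step 19.

Step 6
Reactants: 9 (5E,7R,9E)-7-(TBSO)-6,10,14-trimethylpentadeca-5,9,13-trien-1-yne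
Product: 12 (2E,6E,8R,10E)-8-(TBSO)-3,7,11,15-tetramethylhexadeca-2,6,10,14-tetraen-1-ol, via alkenyldimethylalane 10 (not isolated), via lithium alkenylalanate 11 (not isolated)
Conditions: Me3Al (3 equiv), Cp2ZrCl2 (0.3 equiv), CH2Cl2, 0 °C → rt; then n-BuLi, THF, −78 °C; (CH2O)n, rt; aq. KNaC4H4O6
Reagents that add atoms: trimethylaluminium, C[Al](C)C; paraformaldehyde (as formaldehyde), C=O
Why: Zirconium-catalysed carboalumination (Negishi) adds methyl and aluminium syn across the terminal alkyne with methyl on the internal carbon, and the alanate is hydroxymethylated by formaldehyde with retention, which fixes the (2E) allylic alcohol.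

Step 7
Reactants: 13 5-(TBSO)pentan-1-ol
Product: 14 5-(TBSO)pentanoic acid
Conditions: TEMPO (0.2 equiv), PhI(OAc)2 (2.2 equiv), MeCN/H2O 1:1, rt
Reagents that add atoms: water, O
Why: TEMPO-catalysed oxidation takes the primary alcohol through the aldehyde hydrate to the acid without touching the silyl ether.

Step 8
Reactants: 14 5-(TBSO)pentanoic acid; 12 (2E,6E,8R,10E)-8-(TBSO)-3,7,11,15-tetramethylhexadeca-2,6,10,14-tetraen-1-ol
Product: 15 (2E,6E,8R,10E)-8-(TBSO)-3,7,11,15-tetramethylhexadeca-2,6,10,14-tetraen-1-yl 5-(TBSO)pentanoate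
Conditions: DCC, DMAP (0.1 equiv), CH2Cl2, 0 °C → rt
Reagents that add atoms: none
Why: Steglich esterification joins the two fragments under neutral conditions that leave the silyl ethers and the allylic system intact.

Step 9
Reactants: 15 (2E,6E,8R,10E)-8-(TBSO)-3,7,11,15-tetramethylhexadeca-2,6,10,14-tetraen-1-yl 5-(TBSO)pentanoate
Product: 18 (2S,3R,6E,8R,10E)-8-(TBSO)-2-[3-(TBSO)propyl]-3-ethenyl-3,7,11,15-tetramethylhexadeca-6,10,14-trienoic acid, via boron ketene acetal 16 (not isolated), via acyloxyborane 17 (not isolated)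
Conditions: (S,S)-bromodiazaborolidine controller (1.3 equiv, from the (S,S)-bis-sulfonamide and BBr3), i-Pr2NEt, CH2Cl2, −78 °C, then 4 °C, 72 h; aqueous work-up
Reagents that add atoms: none
Why: Enantioselective Ireland–Claisen rearrangement through a chiral boron ketene acetal: the Z(O) enolate and the (E) allyl unit pass through a chair with the C5 arm and the C12 chain both equatorial, which gives the syn C6/C11 pair including the quaternary carbon, while the C2-symmetric sulfonamide ligand on boron selects the face and so the absolute configuration.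

Step 10
Reactants: 18 (2S,3R,6E,8R,10E)-8-(TBSO)-2-[3-(TBSO)propyl]-3-ethenyl-3,7,11,15-tetramethylhexadeca-6,10,14-trienoic acid
Product: 20 ethyl (2RS,4S,5R,8E,10R,12E)-10-(TBSO)-4-[3-(TBSO)propyl]-5-ethenyl-2,5,9,13,17-pentamethyl-3-oxooctadeca-8,12,16-trienoate, via acyl imidazolide 19 (not isolated)
Conditions: 1,1'-carbonyldiimidazole, THF, rt; then Mg(O2CCH(CH3)CO2Et)2 (from ethyl hydrogen methylmalonate and Mg(OEt)2), THF, 45 °C; aq. HCl
Reagents that add atoms: ethyl hydrogen methylmalonate, CCOC(=O)C(C)C(O)=O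
Why: Masamune–Brooks homologation: the acyl imidazolide C-acylates the magnesium malonate half ester and decarboxylation gives the β-keto ester under neutral conditions, so C6 is not epimerised; the new C2 centre forms as a mixture and disappears in step 11.

Step 11
Reactants: 20 ethyl (2RS,4S,5R,8E,10R,12E)-10-(TBSO)-4-[3-(TBSO)propyl]-5-ethenyl-2,5,9,13,17-pentamethyl-3-oxooctadeca-8,12,16-trienoate
Product: 21 ethyl (2E,4S,5R,8E,10R,12E)-10-(TBSO)-4-[3-(TBSO)propyl]-5-ethenyl-2,5,9,13,17-pentamethyl-3-(tosyloxy)octadeca-2,8,12,16-tetraenoate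
Conditions: TsCl, N-methylimidazole, Et3N, MeCN, 0 °C → rt
Reagents that add atoms: p-toluenesulfonyl chloride, Cc1ccc(cc1)S(Cl)(=O)=O
Why: Enol tosylation of an α-substituted β-keto ester under non-chelating amine conditions should give the (E) isomer, sulfonate trans to the ester, by dipole minimisation in the free enolate; this places the leaving group cis to the C2 methyl.

Step 12
Reactants: 21 ethyl (2E,4S,5R,8E,10R,12E)-10-(TBSO)-4-[3-(TBSO)propyl]-5-ethenyl-2,5,9,13,17-pentamethyl-3-(tosyloxy)octadeca-2,8,12,16-tetraenoate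
Product: 22 ethyl (2E,4S,5S,8E,10R,12E)-5-acetyl-10-(TBSO)-4-[3-(TBSO)propyl]-2,5,9,13,17-pentamethyl-3-(tosyloxy)octadeca-2,8,12,16-tetraenoate
Conditions: PdCl2 (0.2 equiv), CuCl (1 equiv), O2 (1 atm), DMF/H2O 7:1, rt
Reagents that add atoms: water, O
Why: Tsuji–Wacker oxidation: Markovnikov hydroxypalladation of the only monosubstituted alkene gives the methyl ketone, while the trisubstituted alkenes and the electron-poor enol tosylate do not bind divalent palladium under these conditions.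

Step 13
Reactants: 22 ethyl (2E,4S,5S,8E,10R,12E)-5-acetyl-10-(TBSO)-4-[3-(TBSO)propyl]-2,5,9,13,17-pentamethyl-3-(tosyloxy)octadeca-2,8,12,16-tetraenoate
Product: 23 ethyl (2Z,4R,5S,8E,10R,12E)-5-acetyl-10-(TBSO)-4-[3-(TBSO)propyl]-3-ethenyl-2,5,9,13,17-pentamethyloctadeca-2,8,12,16-tetraenoate
Conditions: vinylboronic acid pinacol ester, Pd(OAc)2 (5 mol %), SPhos (10 mol %), K3PO4, THF/H2O, 60 °C
Reagents that add atoms: vinylboronic acid pinacol ester, C=CB1OC(C)(C)C(C)(C)O1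
Why: Suzuki–Miyaura coupling of the activated enol tosylate proceeds with retention, so the vinyl group ends cis to the C2 methyl and the ester cis to C6, the (2Z) dienoate.

Step 14
Reactants: 23 ethyl (2Z,4R,5S,8E,10R,12E)-5-acetyl-10-(TBSO)-4-[3-(TBSO)propyl]-3-ethenyl-2,5,9,13,17-pentamethyloctadeca-2,8,12,16-tetraenoate
Product: 25 ethyl (2Z,4R,5S,8E,10R,12E)-5-acetyl-10-(TBSO)-4-[3-(TBSO)propyl]-3-(2-hydroxyethyl)-2,5,9,13,17-pentamethyloctadeca-2,8,12,16-tetraenoate, via alkylborane 24 (not isolated)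
Conditions: 9-BBN (1.3 equiv), THF, 0 °C → rt; then 30% H2O2, pH 7 phosphate buffer, 0 °C → rt
Reagents that add atoms: hydrogen peroxide, OO
Why: Anti-Markovnikov hydroboration–oxidation: the bulky borane should select the single monosubstituted alkene over the three trisubstituted ones and the hindered ketone, and the neutral oxidation avoids enolisation next to the acrylate.

Step 15
Reactants: 25 ethyl (2Z,4R,5S,8E,10R,12E)-5-acetyl-10-(TBSO)-4-[3-(TBSO)propyl]-3-(2-hydroxyethyl)-2,5,9,13,17-pentamethyloctadeca-2,8,12,16-tetraenoate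
Product: 26 ethyl (2Z,4R,5S,8E,10R,12E)-5-acetyl-10-(TBSO)-4-[3-(TBSO)propyl]-3-(2-iodoethyl)-2,5,9,13,17-pentamethyloctadeca-2,8,12,16-tetraenoate
Conditions: I2, PPh3, imidazole, CH2Cl2, 0 °C
Reagents that add atoms: iodine, II
Why: Garegg–Samuelsson (Appel-type) iodination converts the primary alcohol into the iodide through the alkoxyphosphonium ion without affecting ketone, ester or silyl ethers.

Step 16
Reactants: 26 ethyl (2Z,4R,5S,8E,10R,12E)-5-acetyl-10-(TBSO)-4-[3-(TBSO)propyl]-3-(2-iodoethyl)-2,5,9,13,17-pentamethyloctadeca-2,8,12,16-tetraenoate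
Product: 28 ethyl (2Z)-2-{(2R,3S,4S)-4-hydroxy-3,4-dimethyl-2-[3-(TBSO)propyl]-3-[(3E,5R,7E)-5-(TBSO)-4,8,12-trimethyltrideca-3,7,11-trien-1-yl]cyclohexylidene}propanoate, via alkylsamarium diiodide 27 (not isolated)
Conditions: SmI2 (2.3 equiv), Fe(dbm)3 (tris(dibenzoylmethanato)iron, 2 mol %), THF, −78 °C → rt; aq. NH4Cl
Reagents that add atoms: none
Why: SmI2 reduces the primary C9–I bond through the alkyl radical to the alkylsamarium 27, which adds to the C10 ketone carbonyl; this is a samarium Barbier cyclisation, whose closest known type is the SmI2-promoted ring closure of ω-iodoalkyl ketones to 1-alkylcycloalkanols. The cyclohexane ring C6–C7–C8–C9–C10–C11 closes in the 6-exo-trig mode with the carbonyl oxygen outside the ring. The new stereocentre C10 is controlled by allylic 1,3-strain: the ester on C2 is cis to C6 across the tetrasubstituted C7=C2 alkene, so the C6 side arm must be axial in the chair transition state, and the axial site on C10 that faces this arm then takes the oxygen while the methyl goes equatorial, which is the target arrangement (hydroxyl cis to the C6 arm and to the C11 methyl). The step needs chemoselectivity for the iodide over the ketone and the acrylate, which is secured because primary iodides are reduced first under these conditions, because the fully substituted C7 does not accept the C9 radical in a productive 3-exo closure, and because the ester is held trans to C8 so that C9 cannot reach it. No intermediate is conjugated with C7=C2, so its Z geometry and the C6 and C11 centres cannot change.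

Step 17
Reactants: 28 ethyl (2Z)-2-{(2R,3S,4S)-4-hydroxy-3,4-dimethyl-2-[3-(TBSO)propyl]-3-[(3E,5R,7E)-5-(TBSO)-4,8,12-trimethyltrideca-3,7,11-trien-1-yl]cyclohexylidene}propanoate
Product: 29 (2Z)-2-{(2R,3S,4S)-4-hydroxy-3,4-dimethyl-2-[3-(TBSO)propyl]-3-[(3E,5R,7E)-5-(TBSO)-4,8,12-trimethyltrideca-3,7,11-trien-1-yl]cyclohexylidene}propan-1-ol
Conditions: i-Bu2AlH (4 equiv), CH2Cl2, −78 → −20 °C; aq. KNaC4H4O6
Reagents that add atoms: none
Why: 1,2-Reduction of the tetrasubstituted acrylate by the aluminium hydride should give the allylic alcohol without touching the alkene geometry; the tertiary alkoxide is inert.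

Step 18
Reactants: 29 (2Z)-2-{(2R,3S,4S)-4-hydroxy-3,4-dimethyl-2-[3-(TBSO)propyl]-3-[(3E,5R,7E)-5-(TBSO)-4,8,12-trimethyltrideca-3,7,11-trien-1-yl]cyclohexylidene}propan-1-ol
Product: 30 (2Z)-2-{(2R,3S,4S)-4-hydroxy-3,4-dimethyl-2-[3-(TBSO)propyl]-3-[(3E,5R,7E)-5-(TBSO)-4,8,12-trimethyltrideca-3,7,11-trien-1-yl]cyclohexylidene}propanal
Conditions: MnO2 (25 equiv), CH2Cl2, rt
Reagents that add atoms: none
Why: Manganese dioxide oxidises only the primary allylic alcohol, and the base-free conditions avoid deconjugation or Z/E isomerisation of the enal.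

Step 19
Reactants: 30 (2Z)-2-{(2R,3S,4S)-4-hydroxy-3,4-dimethyl-2-[3-(TBSO)propyl]-3-[(3E,5R,7E)-5-(TBSO)-4,8,12-trimethyltrideca-3,7,11-trien-1-yl]cyclohexylidene}propanal
Product: 31 (2Z)-2-{(2R,3S,4S)-4-hydroxy-2-(3-hydroxypropyl)-3-[(3E,5R,7E)-5-hydroxy-4,8,12-trimethyltrideca-3,7,11-trien-1-yl]-3,4-dimethylcyclohexylidene}propanal
Conditions: HF·pyridine, pyridine, THF, 0 °C → rt
Reagents that add atoms: none
Why: Fluoride-mediated cleavage of both silyl ethers under pyridine buffering should leave the enal and the tertiary alcohol untouched.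

Step 20
Reactants: 31 (2Z)-2-{(2R,3S,4S)-4-hydroxy-2-(3-hydroxypropyl)-3-[(3E,5R,7E)-5-hydroxy-4,8,12-trimethyltrideca-3,7,11-trien-1-yl]-3,4-dimethylcyclohexylidene}propanal
Product: 32 (2Z)-2-{(2R,3S,4S)-2-(3-acetoxypropyl)-3-[(3E,5R,7E)-5-acetoxy-4,8,12-trimethyltrideca-3,7,11-trien-1-yl]-4-hydroxy-3,4-dimethylcyclohexylidene}propanal (CNP0146964.1)
Conditions: Ac2O (3 equiv), pyridine, DMAP (0.1 equiv), CH2Cl2, 0 °C
Reagents that add atoms: acetic anhydride, CC(=O)OC(C)=O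
Why: DMAP-catalysed acetylation takes the primary and the secondary allylic hydroxyl, while the tertiary C10 hydroxyl next to quaternary C11 is too hindered to react at 0 °C.

Compound list
1 | pent-4-ynal | C#CCCC=O | starting material
2 | 2-(triphenylphosphoranylidene)propanal | CC(C=O)=P(c1ccccc1)(c1ccccc1)c1ccccc1 | starting material
3 | (E)-2-methylhept-2-en-6-ynal | C#CCC/C=C(\C)C=O | intermediate
4 | geranyl chloride ((E)-1-chloro-3,7-dimethylocta-2,6-diene) | ClC/C=C(\C)CCC=C(C)C | starting material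
5 | geranylbarium chloride | Cl[Ba]C/C=C(\C)CCC=C(C)C | intermediate
6 | rac-(5E,9E)-6,10,14-trimethylpentadeca-5,9,13-trien-1-yn-7-ol | C#CCC/C=C(\C)C(O)C/C=C(\C)CCC=C(C)C | intermediate
7 | (5E,9E)-6,10,14-trimethylpentadeca-5,9,13-trien-1-yn-7-one | C#CCC/C=C(\C)C(=O)C/C=C(\C)CCC=C(C)C | intermediate
8 | (5E,7R,9E)-6,10,14-trimethylpentadeca-5,9,13-trien-1-yn-7-ol | C#CCC/C=C(\C)[C@@H](C/C=C(\C)CCC=C(C)C)O | intermediate
9 | (5E,7R,9E)-7-(TBSO)-6,10,14-trimethylpentadeca-5,9,13-trien-1-yne | C#CCC/C=C(\C)[C@@H](C/C=C(\C)CCC=C(C)C)O[Si](C)(C)C(C)(C)C | intermediate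
10 | (E)-alkenyldimethylalane from 9 (Al and new methyl cis) | C[Al](C)/C=C(\C)CC/C=C(\C)[C@@H](C/C=C(\C)CCC=C(C)C)O[Si](C)(C)C(C)(C)C | intermediate
11 | lithium butyl(alkenyl)dimethylalanate from 10 | [Li+].CCCC[Al-](C)(C)/C=C(\C)CC/C=C(\C)[C@@H](C/C=C(\C)CCC=C(C)C)O[Si](C)(C)C(C)(C)C | intermediate
12 | (2E,6E,8R,10E)-8-(TBSO)-3,7,11,15-tetramethylhexadeca-2,6,10,14-tetraen-1-ol | OC/C=C(\C)CC/C=C(\C)[C@@H](C/C=C(\C)CCC=C(C)C)O[Si](C)(C)C(C)(C)C | intermediate
13 | 5-(TBSO)pentan-1-ol | OCCCCCO[Si](C)(C)C(C)(C)C | starting material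
14 | 5-(TBSO)pentanoic acid | OC(=O)CCCCO[Si](C)(C)C(C)(C)C | intermediate
15 | (2E,6E,8R,10E)-8-(TBSO)-3,7,11,15-tetramethylhexadeca-2,6,10,14-tetraen-1-yl 5-(TBSO)pentanoate | CC(C)(C)[Si](C)(C)OCCCCC(=O)OC/C=C(\C)CC/C=C(\C)[C@@H](C/C=C(\C)CCC=C(C)C)O[Si](C)(C)C(C)(C)C | intermediate
16 | Z(O) boron ketene acetal of 15 with the (S,S)-diazaborolidine | CC(C)(C)[Si](C)(C)OCCC/C=C(\OB1N(S(=O)(=O)c2cc(C(F)(F)F)cc(C(F)(F)F)c2)[C@@H](c2ccccc2)[C@H](c2ccccc2)N1S(=O)(=O)c1cc(C(F)(F)F)cc(C(F)(F)F)c1)OC/C=C(\C)CC/C=C(\C)[C@@H](C/C=C(\C)CCC=C(C)C)O[Si](C)(C)C(C)(C)C | intermediate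
17 | acyloxyborane of acid 18 with the (S,S)-diazaborolidine | CC(C)(C)[Si](C)(C)OCCC[C@@H]([C@](C)(CC/C=C(\C)[C@@H](C/C=C(\C)CCC=C(C)C)O[Si](C)(C)C(C)(C)C)C=C)C(=O)OB1N(S(=O)(=O)c2cc(C(F)(F)F)cc(C(F)(F)F)c2)[C@@H](c2ccccc2)[C@H](c2ccccc2)N1S(=O)(=O)c1cc(C(F)(F)F)cc(C(F)(F)F)c1 | intermediate
18 | (2S,3R,6E,8R,10E)-8-(TBSO)-2-[3-(TBSO)propyl]-3-ethenyl-3,7,11,15-tetramethylhexadeca-6,10,14-trienoic acid | CC(C)(C)[Si](C)(C)OCCC[C@@H]([C@](C)(CC/C=C(\C)[C@@H](C/C=C(\C)CCC=C(C)C)O[Si](C)(C)C(C)(C)C)C=C)C(O)=O | intermediate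
19 | acyl imidazolide of 18 | CC(C)(C)[Si](C)(C)OCCC[C@@H]([C@](C)(CC/C=C(\C)[C@@H](C/C=C(\C)CCC=C(C)C)O[Si](C)(C)C(C)(C)C)C=C)C(=O)n1ccnc1 | intermediate
20 | ethyl (2RS,4S,5R,8E,10R,12E)-10-(TBSO)-4-[3-(TBSO)propyl]-5-ethenyl-2,5,9,13,17-pentamethyl-3-oxooctadeca-8,12,16-trienoate | CC(C)(C)[Si](C)(C)OCCC[C@@H]([C@](C)(CC/C=C(\C)[C@@H](C/C=C(\C)CCC=C(C)C)O[Si](C)(C)C(C)(C)C)C=C)C(=O)C(C)C(=O)OCC | intermediate
21 | ethyl (2E,4S,5R,8E,10R,12E)-10-(TBSO)-4-[3-(TBSO)propyl]-5-ethenyl-2,5,9,13,17-pentamethyl-3-(tosyloxy)octadeca-2,8,12,16-tetraenoate | CC(C)(C)[Si](C)(C)OCCC[C@@H]([C@](C)(CC/C=C(\C)[C@@H](C/C=C(\C)CCC=C(C)C)O[Si](C)(C)C(C)(C)C)C=C)/C(OS(=O)(=O)c1ccc(C)cc1)=C(/C)C(=O)OCC | intermediate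
22 | ethyl (2E,4S,5S,8E,10R,12E)-5-acetyl-10-(TBSO)-4-[3-(TBSO)propyl]-2,5,9,13,17-pentamethyl-3-(tosyloxy)octadeca-2,8,12,16-tetraenoate | CC(C)(C)[Si](C)(C)OCCC[C@@H]([C@](C)(CC/C=C(\C)[C@@H](C/C=C(\C)CCC=C(C)C)O[Si](C)(C)C(C)(C)C)C(C)=O)/C(OS(=O)(=O)c1ccc(C)cc1)=C(/C)C(=O)OCC | intermediate
23 | ethyl (2Z,4R,5S,8E,10R,12E)-5-acetyl-10-(TBSO)-4-[3-(TBSO)propyl]-3-ethenyl-2,5,9,13,17-pentamethyloctadeca-2,8,12,16-tetraenoate | CC(C)(C)[Si](C)(C)OCCC[C@@H]([C@](C)(CC/C=C(\C)[C@@H](C/C=C(\C)CCC=C(C)C)O[Si](C)(C)C(C)(C)C)C(C)=O)/C(C=C)=C(/C)C(=O)OCC | intermediate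
24 | B-alkyl-9-borabicyclo[3.3.1]nonane adduct of 23 (boron on C9) | CC(C)(C)[Si](C)(C)OCCC[C@@H]([C@](C)(CC/C=C(\C)[C@@H](C/C=C(\C)CCC=C(C)C)O[Si](C)(C)C(C)(C)C)C(C)=O)/C(CCB1C2CCCC1CCC2)=C(/C)C(=O)OCC | intermediate
25 | ethyl (2Z,4R,5S,8E,10R,12E)-5-acetyl-10-(TBSO)-4-[3-(TBSO)propyl]-3-(2-hydroxyethyl)-2,5,9,13,17-pentamethyloctadeca-2,8,12,16-tetraenoate | CC(C)(C)[Si](C)(C)OCCC[C@@H]([C@](C)(CC/C=C(\C)[C@@H](C/C=C(\C)CCC=C(C)C)O[Si](C)(C)C(C)(C)C)C(C)=O)/C(CCO)=C(/C)C(=O)OCC | intermediate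
26 | ethyl (2Z,4R,5S,8E,10R,12E)-5-acetyl-10-(TBSO)-4-[3-(TBSO)propyl]-3-(2-iodoethyl)-2,5,9,13,17-pentamethyloctadeca-2,8,12,16-tetraenoate | CC(C)(C)[Si](C)(C)OCCC[C@@H]([C@](C)(CC/C=C(\C)[C@@H](C/C=C(\C)CCC=C(C)C)O[Si](C)(C)C(C)(C)C)C(C)=O)/C(CCI)=C(/C)C(=O)OCC | intermediate
27 | alkylsamarium diiodide from 26 (samarium on C9) | CC(C)(C)[Si](C)(C)OCCC[C@@H]([C@](C)(CC/C=C(\C)[C@@H](C/C=C(\C)CCC=C(C)C)O[Si](C)(C)C(C)(C)C)C(C)=O)/C(CC[Sm](I)I)=C(/C)C(=O)OCC | intermediate
28 | ethyl (2Z)-2-{(2R,3S,4S)-4-hydroxy-3,4-dimethyl-2-[3-(TBSO)propyl]-3-[(3E,5R,7E)-5-(TBSO)-4,8,12-trimethyltrideca-3,7,11-trien-1-yl]cyclohexylidene}propanoate | CC(C)(C)[Si](C)(C)OCCC[C@@H]1/C(=C(/C)C(=O)OCC)CC[C@](C)(O)[C@@]1(C)CC/C=C(\C)[C@@H](C/C=C(\C)CCC=C(C)C)O[Si](C)(C)C(C)(C)C | intermediate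
29 | (2Z)-2-{(2R,3S,4S)-4-hydroxy-3,4-dimethyl-2-[3-(TBSO)propyl]-3-[(3E,5R,7E)-5-(TBSO)-4,8,12-trimethyltrideca-3,7,11-trien-1-yl]cyclohexylidene}propan-1-ol | CC(C)(C)[Si](C)(C)OCCC[C@@H]1/C(=C(/C)CO)CC[C@](C)(O)[C@@]1(C)CC/C=C(\C)[C@@H](C/C=C(\C)CCC=C(C)C)O[Si](C)(C)C(C)(C)C | intermediate
30 | (2Z)-2-{(2R,3S,4S)-4-hydroxy-3,4-dimethyl-2-[3-(TBSO)propyl]-3-[(3E,5R,7E)-5-(TBSO)-4,8,12-trimethyltrideca-3,7,11-trien-1-yl]cyclohexylidene}propanal | CC(C)(C)[Si](C)(C)OCCC[C@@H]1/C(=C(/C)C=O)CC[C@](C)(O)[C@@]1(C)CC/C=C(\C)[C@@H](C/C=C(\C)CCC=C(C)C)O[Si](C)(C)C(C)(C)C | intermediate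
31 | (2Z)-2-{(2R,3S,4S)-4-hydroxy-2-(3-hydroxypropyl)-3-[(3E,5R,7E)-5-hydroxy-4,8,12-trimethyltrideca-3,7,11-trien-1-yl]-3,4-dimethylcyclohexylidene}propanal | OCCC[C@@H]1/C(=C(/C)C=O)CC[C@](C)(O)[C@@]1(C)CC/C=C(\C)[C@@H](C/C=C(\C)CCC=C(C)C)O | intermediate
32 | (2Z)-2-{(2R,3S,4S)-2-(3-acetoxypropyl)-3-[(3E,5R,7E)-5-acetoxy-4,8,12-trimethyltrideca-3,7,11-trien-1-yl]-4-hydroxy-3,4-dimethylcyclohexylidene}propanal (CNP0146964.1) | CC(=O)OCCC[C@@H]1/C(=C(/C)C=O)CC[C@](C)(O)[C@@]1(C)CC/C=C(\C)[C@@H](C/C=C(\C)CCC=C(C)C)OC(C)=O | target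

Total step count: 20. Longest linear sequence: 19 steps (steps 1–6, then 8–20).

Steps most likely to fail

Step 9. What may go wrong is loss of enantiofacial control, or leakage to the E(O) enolate, in the slow boron-mediated rearrangement of this hindered ester. Fallback: from 15, the lithium Z(O) enolate is formed with LiN(i-Pr)2 in THF/DMPU at −78 °C and trapped with Me3SiCl to give the silyl ketene acetal F1, which should rearrange on warming to the trimethylsilyl ester F2. Hydrolytic work-up then gives the syn acid as 18 together with its (2R,3S) diastereomer F3 (diastereomers because of the fixed 8R centre). These are separated by preparative HPLC or as their (S)-1-phenylethylammonium salts, and 18 rejoins the route at step 10.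

Step 14. What may go wrong is competing conjugate hydride delivery to the dienoate, or reduction of the ketone, during hydroboration. Fallback: from 22, Negishi coupling with (1,3-dioxolan-2-ylmethyl)zinc bromide (PdCl2(dppf), THF, 60 °C) should give the dioxolane F4 with retention of alkene geometry. The acetal is cleaved in the presence of the silyl ethers with Et3SiOTf and 2,4,6-collidine followed by water to give the keto aldehyde F5. This is reduced at once with NaBH4 in MeOH at −78 °C (aldehyde before the hindered ketone) to 25.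

Step 16. What may go wrong is quenching of the alkylsamarium before ring closure, competing reduction of the ketone, or too small a facial bias if the transition state leaves the strain-locked chair. Fallback: from 25, Dess–Martin oxidation gives the keto aldehyde F5 already described. SmI2 with t-BuOH in THF at −78 °C then effects an intramolecular pinacol coupling, the aldehyde ketyl adding to the ketone within a samarium chelate, to give the cis-diol F6. The secondary hydroxyl alone is thioacylated with PhOC(S)Cl and pyridine to the thionocarbonate F7, and Barton–McCombie reduction (Bu3SnH, AIBN, toluene, 80 °C) removes the C9 oxygen to return to 28.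

Further compounds
F1 | step 9 | Z(O) trimethylsilyl ketene acetal of 15 | CC(C)(C)[Si](C)(C)OCCC/C=C(\O[Si](C)(C)C)OC/C=C(\C)CC/C=C(\C)[C@@H](C/C=C(\C)CCC=C(C)C)O[Si](C)(C)C(C)(C)C
F2 | step 9 | trimethylsilyl ester of the syn acid (both antipodal forms at C6/C11; 8R fixed) | CC(C)(C)[Si](C)(C)OCCCC(C(C)(CC/C=C(\C)[C@@H](C/C=C(\C)CCC=C(C)C)O[Si](C)(C)C(C)(C)C)C=C)C(=O)O[Si](C)(C)C
F3 | step 9 | (2R,3S,6E,8R,10E) diastereomer of acid 18 | CC(C)(C)[Si](C)(C)OCCC[C@H]([C@@](C)(CC/C=C(\C)[C@@H](C/C=C(\C)CCC=C(C)C)O[Si](C)(C)C(C)(C)C)C=C)C(O)=O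
F4 | step 14 | ethyl (2Z,4R,5S,8E,10R,12E)-5-acetyl-10-(TBSO)-4-[3-(TBSO)propyl]-3-(1,3-dioxolan-2-ylmethyl)-2,5,9,13,17-pentamethyloctadeca-2,8,12,16-tetraenoate | CC(C)(C)[Si](C)(C)OCCC[C@@H]([C@](C)(CC/C=C(\C)[C@@H](C/C=C(\C)CCC=C(C)C)O[Si](C)(C)C(C)(C)C)C(C)=O)/C(CC1OCCO1)=C(/C)C(=O)OCC
F5 | step 14 | ethyl (2Z,4R,5S,8E,10R,12E)-5-acetyl-10-(TBSO)-4-[3-(TBSO)propyl]-2,5,9,13,17-pentamethyl-3-(2-oxoethyl)octadeca-2,8,12,16-tetraenoate | CC(C)(C)[Si](C)(C)OCCC[C@@H]([C@](C)(CC/C=C(\C)[C@@H](C/C=C(\C)CCC=C(C)C)O[Si](C)(C)C(C)(C)C)C(C)=O)/C(CC=O)=C(/C)C(=O)OCC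
F6 | step 16 | C9-hydroxy derivative of 28 (cis-9,10-diol; other centres as in 28) | CC(C)(C)[Si](C)(C)OCCC[C@@H]1/C(=C(/C)C(=O)OCC)CC(O)[C@](C)(O)[C@@]1(C)CC/C=C(\C)[C@@H](C/C=C(\C)CCC=C(C)C)O[Si](C)(C)C(C)(C)C
F7 | step 16 | C9 O-(phenoxythiocarbonyl) derivative of F6 | CC(C)(C)[Si](C)(C)OCCC[C@@H]1/C(=C(/C)C(=O)OCC)CC(OC(=S)Oc2ccccc2)[C@](C)(O)[C@@]1(C)CC/C=C(\C)[C@@H](C/C=C(\C)CCC=C(C)C)O[Si](C)(C)C(C)(C)C
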